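**Plan**

1. Rings are lettered A–F along the chain as in the SMILES (A = 2-aryloxyphloroglucinol end, F = 3,4,5-trihydroxyphenoxy end). Remark on the chemistry: the molecule has no stereocentre and no resolvable axis, so it is achiral and no stereocontrol is needed.
2. Cuts, in order: the thirteen O–CH3 bonds on rings B–F; the C2–C1 bond of ring A; the C4–C5 bond and the ArO–CH2 bond of a six-carbon chain; then the four diaryl ether C–O bonds B/C, C/D, D/E and E/F.
3. Feature used: ring A is a benzene-1,3,5-triol whose C2, the carbon between the C1 and C3 hydroxyls, carries the ether oxygen to ring B C1. In the cyclohexane-1,3,5-trione tautomer this C2 is sp3 and corresponds to C6 of a 6-aryloxy-3,5-dioxohexanoate, so ring A can be closed by a Claisen condensation onto the ester carbon.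
4. Forward: rings F, E, D, C, B are joined in that order by four rounds of Cu-catalysed O-arylation with a bromobenzaldehyde followed by Dakin oxidation (the formyl group first activates the bromide, then becomes the next phenol oxygen). The chain is attached by Williamson alkylation and acetoacetate dianion acylation; ring A, the only ring made, closes last; global demethylation finishes.

Key step: step 11

**Route**

Step 1
Reactants: 1 3,4,5-trimethoxyphenol; 2 4-bromo-3,5-dimethoxybenzaldehyde
Product: 3 3,5-dimethoxy-4-(3,4,5-trimethoxyphenoxy)benzaldehyde (dimer aldehyde of rings E–F)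
Conditions: CuI (10 mol %), picolinic acid (20 mol %), K3PO4, DMSO, 90 °C, Ar
Reagents that add atoms: none
Why: Ullmann-type Cu-catalysed O-arylation, in which the para-formyl group activates the C–Br bond of 2, the phenoxide of 1 is unhindered and electron-rich, and the picolinic acid ligand system is one established for aryl halides with two ortho substituents.

Step 2
Reactants: 3 dimer aldehyde
Product: 5 3,5-dimethoxy-4-(3,4,5-trimethoxyphenoxy)phenol (dimer phenol), via dimer formate 4 (not isolated)
Conditions: mCPBA, CH2Cl2, 0 °C → rt; aq Na2SO3/NaHCO3 wash; then K2CO3 (cat.), MeOH, rt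
Reagents that add atoms: mCPBA, OOC(=O)c1cccc(Cl)c1
Why: Dakin-type Baeyer–Villiger oxidation, in which the aryl group carrying a para-aryloxy donor should migrate in preference to hydride and the resulting aryl formate is cleaved by mild methanolysis.

Step 3
Reactants: 5 dimer phenol; 6 2-bromo-3,4,5-trimethoxybenzaldehyde
Product: 7 2-[3,5-dimethoxy-4-(3,4,5-trimethoxyphenoxy)phenoxy]-3,4,5-trimethoxybenzaldehyde (trimer aldehyde of rings D–F)
Conditions: CuI (10 mol %), picolinic acid (20 mol %), K3PO4, DMSO, 90 °C, Ar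
Reagents that add atoms: none
Why: Ullmann-type O-arylation of an unhindered phenoxide (two ortho hydrogens) with a bromide activated by its ortho-formyl group, the classical pattern for diaryl ethers from 2-bromobenzaldehydes and 2-bromobenzoates.

Step 4
Reactants: 7 trimer aldehyde
Product: 9 2-[3,5-dimethoxy-4-(3,4,5-trimethoxyphenoxy)phenoxy]-3,4,5-trimethoxyphenol (trimer phenol), via trimer formate 8 (not isolated)
Conditions: mCPBA, CH2Cl2, 0 °C → rt; aq Na2SO3/NaHCO3 wash; then K2CO3 (cat.), MeOH, rt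
Reagents that add atoms: mCPBA, OOC(=O)c1cccc(Cl)c1
Why: Dakin-type Baeyer–Villiger oxidation, favoured here by a para-methoxy and an ortho-aryloxy donor on the migrating ring.

Step 5
Reactants: 9 trimer phenol; 2 4-bromo-3,5-dimethoxybenzaldehyde
Product: 10 4-{2-[3,5-dimethoxy-4-(3,4,5-trimethoxyphenoxy)phenoxy]-3,4,5-trimethoxyphenoxy}-3,5-dimethoxybenzaldehyde (tetramer aldehyde of rings C–F)
Conditions: CuI (20 mol %), picolinic acid (40 mol %), K3PO4, DMSO, 110 °C, Ar
Reagents that add atoms: none
Why: Ullmann-type O-arylation as in step 1, here forming a tri-ortho-substituted ether, for which the para-formyl activation of 2 and a ligand system developed for hindered diaryl ethers should suffice at higher loading and temperature.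

Step 6
Reactants: 10 tetramer aldehyde
Product: 12 4-{2-[3,5-dimethoxy-4-(3,4,5-trimethoxyphenoxy)phenoxy]-3,4,5-trimethoxyphenoxy}-3,5-dimethoxyphenol (tetramer phenol), via tetramer formate 11 (not isolated)
Conditions: mCPBA, CH2Cl2, 0 °C → rt; aq Na2SO3/NaHCO3 wash; then K2CO3 (cat.), MeOH, rt
Reagents that add atoms: mCPBA, OOC(=O)c1cccc(Cl)c1
Why: Dakin-type Baeyer–Villiger oxidation, the same transformation as step 2 on the same 4-aryloxy-3,5-dimethoxybenzaldehyde substructure.

Step 7
Reactants: 12 tetramer phenol; 6 2-bromo-3,4,5-trimethoxybenzaldehyde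
Product: 13 2-(4-{2-[3,5-dimethoxy-4-(3,4,5-trimethoxyphenoxy)phenoxy]-3,4,5-trimethoxyphenoxy}-3,5-dimethoxyphenoxy)-3,4,5-trimethoxybenzaldehyde (pentamer aldehyde of rings B–F)
Conditions: CuI (10 mol %), picolinic acid (20 mol %), K3PO4, DMSO, 90 °C, Ar
Reagents that add atoms: none
Why: Ullmann-type O-arylation of the same kind as step 3, since phenol 12 again has two ortho hydrogens and the bromide is ortho-formyl-activated.

Step 8
Reactants: 13 pentamer aldehyde
Product: 15 2-(4-{2-[3,5-dimethoxy-4-(3,4,5-trimethoxyphenoxy)phenoxy]-3,4,5-trimethoxyphenoxy}-3,5-dimethoxyphenoxy)-3,4,5-trimethoxyphenol (pentamer phenol ArOH), via pentamer formate 14 (not isolated)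
Conditions: mCPBA, CH2Cl2, 0 °C → rt; aq Na2SO3/NaHCO3 wash; then K2CO3 (cat.), MeOH, rt
Reagents that add atoms: mCPBA, OOC(=O)c1cccc(Cl)c1
Why: Dakin-type Baeyer–Villiger oxidation on the same 2-aryloxy-3,4,5-trimethoxybenzaldehyde substructure as in step 4.

Step 9
Reactants: 15 pentamer phenol ArOH; 16 2-chloro-N-methoxy-N-methylacetamide
Product: 17 N-methoxy-N-methyl-2-(ArO)acetamide (Ar = permethylated B–F pentamer aryl of 15)
Conditions: K2CO3, NaI (cat.), DMF, 60 °C, Ar
Reagents that add atoms: none
Why: Williamson ether synthesis by iodide-assisted SN2 displacement on an α-halo amide, with the phenoxide as the only nucleophile and the Weinreb amide inert to carbonate.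

Step 10
Reactants: 17 aryloxy Weinreb amide; 18 methyl acetoacetate
Product: 20 methyl 6-(ArO)-3,5-dioxohexanoate, via methyl acetoacetate dianion 19 (not isolated)
Conditions: 18 (3 equiv), LDA (6 equiv), THF, −78 → 0 °C; then 17, −78 → 0 °C; AcOH quench
Reagents that add atoms: none
Why: Acylation of the acetoacetate dianion at its terminal carbon by a Weinreb amide, whose chelated tetrahedral adduct persists until the quench and so prevents over-addition and consumption of dianion by the acidic 1,3-diketone product.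

Step 11
Reactants: 20 methyl 6-(ArO)-3,5-dioxohexanoate
Product: 22 2-(ArO)benzene-1,3,5-triol (hexamer with free ring A triol and thirteen methyl ethers), via 2-aryloxycyclohexane-1,3,5-trione 21 (not isolated)
Conditions: NaOMe (3 equiv), diglyme–MeOH, 65 → 140 °C with MeOH distilled off, Ar; then degassed 1 M HCl, 0 °C
Reagents that add atoms: none
Why: Methoxide converts 20 into its enolates; C2–H and C4–H are the more acidic sites, but they equilibrate with the C6 enolate (α to the C5 ketone and acidified by the aryloxy oxygen), which alone can reach the C1 ester carbonyl through a six-membered transition state, and addition–elimination with loss of methoxide should give trione 21, which tautomerises to the aromatic triol and leaves the equilibrium as its phenoxide. The closest known reaction type is the intramolecular Claisen (Dieckmann-type) cyclisation of β,δ-diketo and β-polyketo esters to phloroglucinols, the laboratory counterpart of triketide cyclisation. Ring A closes in the 6-(enolendo)-exo-trig mode by formation of the C6–C1 bond, and no stereocentre arises. The selectivity needed is C-acylation at C6 over O-acylation by the C5 enolate oxygen (lactonisation to a 4-hydroxy-2-pyrone); under methoxide the lactone is reopened to 20 whereas aromatisation is irreversible, so the material should funnel to 22. No carbon of the chain can close a five- or six-membered ring by aldol addition, and the ether oxygen is already in place as an alkyl aryl ether, so no arylation at a carbon flanked by two oxygens is required.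

Step 12
Reactants: 22 hexamer tridecamethyl ether
Product: 23 CNP0218077.0, 2-{2-[4-(2-{3,5-dihydroxy-4-(3,4,5-trihydroxyphenoxy)phenoxy}-3,4,5-trihydroxyphenoxy)-3,5-dihydroxyphenoxy]-3,4,5-trihydroxyphenoxy}benzene-1,3,5-triol
Conditions: BBr3 (30 equiv), CH2Cl2, −78 °C → rt, Ar; then H2O, 0 °C; degassed work-up, reversed-phase purification
Reagents that add atoms: none
Why: Lewis-acid-mediated aryl methyl ether cleavage, in which bromide attacks the methyl carbon of each BBr3-complexed methoxy group in an SN2 step while the diaryl ether oxygens, having no sp3 carbon to lose, should stay intact.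

**Compound list**

1 | 3,4,5-trimethoxyphenol | COc1cc(O)cc(OC)c1OC | starting material
2 | 4-bromo-3,5-dimethoxybenzaldehyde | COc1cc(C=O)cc(OC)c1Br | starting material
3 | 3,5-dimethoxy-4-(3,4,5-trimethoxyphenoxy)benzaldehyde (dimer aldehyde) | O=Cc1cc(OC)c(Oc2cc(OC)c(OC)c(OC)c2)c(OC)c1 | intermediate
4 | 3,5-dimethoxy-4-(3,4,5-trimethoxyphenoxy)phenyl formate (dimer formate, not isolated) | O=COc1cc(OC)c(Oc2cc(OC)c(OC)c(OC)c2)c(OC)c1 | intermediate
5 | 3,5-dimethoxy-4-(3,4,5-trimethoxyphenoxy)phenol (dimer phenol) | Oc1cc(OC)c(Oc2cc(OC)c(OC)c(OC)c2)c(OC)c1 | intermediate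
6 | 2-bromo-3,4,5-trimethoxybenzaldehyde | COc1cc(C=O)c(Br)c(OC)c1OC | starting material
7 | trimer aldehyde, 2-[3,5-dimethoxy-4-(3,4,5-trimethoxyphenoxy)phenoxy]-3,4,5-trimethoxybenzaldehyde | O=Cc1cc(OC)c(OC)c(OC)c1Oc1cc(OC)c(Oc2cc(OC)c(OC)c(OC)c2)c(OC)c1 | intermediate
8 | trimer formate, formate ester of phenol 9 (not isolated) | O=COc1cc(OC)c(OC)c(OC)c1Oc1cc(OC)c(Oc2cc(OC)c(OC)c(OC)c2)c(OC)c1 | intermediate
9 | trimer phenol, 2-[3,5-dimethoxy-4-(3,4,5-trimethoxyphenoxy)phenoxy]-3,4,5-trimethoxyphenol | Oc1cc(OC)c(OC)c(OC)c1Oc1cc(OC)c(Oc2cc(OC)c(OC)c(OC)c2)c(OC)c1 | intermediate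
10 | tetramer aldehyde, 4-{2-[3,5-dimethoxy-4-(3,4,5-trimethoxyphenoxy)phenoxy]-3,4,5-trimethoxyphenoxy}-3,5-dimethoxybenzaldehyde | O=Cc1cc(OC)c(Oc2cc(OC)c(OC)c(OC)c2Oc2cc(OC)c(Oc3cc(OC)c(OC)c(OC)c3)c(OC)c2)c(OC)c1 | intermediate
11 | tetramer formate, formate ester of phenol 12 (not isolated) | O=COc1cc(OC)c(Oc2cc(OC)c(OC)c(OC)c2Oc2cc(OC)c(Oc3cc(OC)c(OC)c(OC)c3)c(OC)c2)c(OC)c1 | intermediate
12 | tetramer phenol, 4-{2-[3,5-dimethoxy-4-(3,4,5-trimethoxyphenoxy)phenoxy]-3,4,5-trimethoxyphenoxy}-3,5-dimethoxyphenol | Oc1cc(OC)c(Oc2cc(OC)c(OC)c(OC)c2Oc2cc(OC)c(Oc3cc(OC)c(OC)c(OC)c3)c(OC)c2)c(OC)c1 | intermediate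
13 | pentamer aldehyde, 2-(4-{2-[3,5-dimethoxy-4-(3,4,5-trimethoxyphenoxy)phenoxy]-3,4,5-trimethoxyphenoxy}-3,5-dimethoxyphenoxy)-3,4,5-trimethoxybenzaldehyde | O=Cc1cc(OC)c(OC)c(OC)c1Oc1cc(OC)c(Oc2cc(OC)c(OC)c(OC)c2Oc2cc(OC)c(Oc3cc(OC)c(OC)c(OC)c3)c(OC)c2)c(OC)c1 | intermediate
14 | pentamer formate, formate ester of phenol 15 (not isolated) | O=COc1cc(OC)c(OC)c(OC)c1Oc1cc(OC)c(Oc2cc(OC)c(OC)c(OC)c2Oc2cc(OC)c(Oc3cc(OC)c(OC)c(OC)c3)c(OC)c2)c(OC)c1 | intermediate
15 | pentamer phenol ArOH, 2-(4-{2-[3,5-dimethoxy-4-(3,4,5-trimethoxyphenoxy)phenoxy]-3,4,5-trimethoxyphenoxy}-3,5-dimethoxyphenoxy)-3,4,5-trimethoxyphenol | Oc1cc(OC)c(OC)c(OC)c1Oc1cc(OC)c(Oc2cc(OC)c(OC)c(OC)c2Oc2cc(OC)c(Oc3cc(OC)c(OC)c(OC)c3)c(OC)c2)c(OC)c1 | intermediate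
16 | 2-chloro-N-methoxy-N-methylacetamide | CON(C)C(=O)CCl | starting material
17 | N-methoxy-N-methyl-2-(ArO)acetamide, Ar = aryl group of 15 | CON(C)C(=O)COc1cc(OC)c(OC)c(OC)c1Oc1cc(OC)c(Oc2cc(OC)c(OC)c(OC)c2Oc2cc(OC)c(Oc3cc(OC)c(OC)c(OC)c3)c(OC)c2)c(OC)c1 | intermediate
18 | methyl acetoacetate | COC(=O)CC(C)=O | starting material
19 | dilithium dianion of methyl acetoacetate (not isolated) | [Li+].[Li+].[CH2-]C(=O)[CH-]C(=O)OC | intermediate
20 | methyl 6-(ArO)-3,5-dioxohexanoate | COC(=O)CC(=O)CC(=O)COc1cc(OC)c(OC)c(OC)c1Oc1cc(OC)c(Oc2cc(OC)c(OC)c(OC)c2Oc2cc(OC)c(Oc3cc(OC)c(OC)c(OC)c3)c(OC)c2)c(OC)c1 | intermediate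
21 | 2-(ArO)cyclohexane-1,3,5-trione (not isolated) | O=C1CC(=O)C(Oc2cc(OC)c(OC)c(OC)c2Oc2cc(OC)c(Oc3cc(OC)c(OC)c(OC)c3Oc3cc(OC)c(Oc4cc(OC)c(OC)c(OC)c4)c(OC)c3)c(OC)c2)C(=O)C1 | intermediate
22 | 2-(ArO)benzene-1,3,5-triol, hexamer with thirteen methyl ethers | Oc1cc(O)c(Oc2cc(OC)c(OC)c(OC)c2Oc2cc(OC)c(Oc3cc(OC)c(OC)c(OC)c3Oc3cc(OC)c(Oc4cc(OC)c(OC)c(OC)c4)c(OC)c3)c(OC)c2)c(O)c1 | intermediate
23 | CNP0218077.0, fully deprotected hexamer (achiral) | Oc1cc(O)c(Oc2cc(O)c(O)c(O)c2Oc2cc(O)c(Oc3cc(O)c(O)c(O)c3Oc3cc(O)c(Oc4cc(O)c(O)c(O)c4)c(O)c3)c(O)c2)c(O)c1 | target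

**Totals and risks**

Total step count: 12. Longest linear sequence: 12 steps (1 → 23).

Steps most likely to fail:

1. Step 11. The C6 enolate may be too sparsely populated beside the C2/C4 enolates, so that the chain rests as its enolate, drifts into lactonisation, or fragments by retro-Claisen cleavage at the temperature needed; partial loss of methyl groups under hot methoxide would be harmless because step 12 removes them all. The fallback sets out from pentamer phenol 15 and comes back at target 23; it brings ring A in as a preformed arene by a fifth round of the chemistry of steps 5 and 6. Cu-catalysed arylation of 15 with bromide 2 (CuI, picolinic acid, K3PO4, DMSO, 110 °C) should give the hexamer aldehyde F1. mCPBA in CH2Cl2 should convert it into the hexamer formate F2, whose methanolysis (cat. K2CO3, MeOH) should give the hexamer phenol F3, a 4-(ArO)-3,5-dimethoxyphenol. BBr3 under the conditions of step 12 should then cleave all fifteen methyl ethers to give 23.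

2. Step 5. The C–O bond formation may stall because the bromide is flanked by two methoxy groups and the phenoxide carries an ortho-aryloxy group, leaving hydrodebromination of 2 and oxidative decay of the electron-rich phenoxide as the faster processes. The fallback sets out from trimer phenol 9 and comes back at tetramer aldehyde 10. It replaces copper catalysis by an uncatalysed addition–elimination (SNAr): the caesium phenoxide of 9 is heated with 4-fluoro-3,5-dimethoxybenzaldehyde (Cs2CO3, DMSO, 120 °C), where the small fluoride leaving group and the para-formyl-stabilised Meisenheimer adduct should tolerate the congestion better; the product is 10 itself, so no compound outside the list is made (F0).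

3. Step 12. Cleavage of thirteen ethers may stop short on the crowded 1,2,3-trioxygenated rings, and the pyrogallol-type rings of the free polyphenol may oxidise during aqueous work-up and chromatography. The fallback sets out from 22 and comes back at 23 by a derivatise–purify–release sequence. After BBr3 treatment and quench the crude polyphenol is not purified but acetylated at once (Ac2O, pyridine, cat. DMAP) to the hexadeca-acetate F4, which should be stable to air and silica and separable from under-demethylated material. Degassed acid methanolysis (HCl generated from AcCl in MeOH, rt) should then release 23 without exposure to base.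

**Further compounds**

F1 | step 11 | hexamer aldehyde, 4-(ArO)-3,5-dimethoxybenzaldehyde (Ar = aryl group of 15) | COc1cc(C=O)cc(OC)c1Oc1cc(OC)c(OC)c(OC)c1Oc1cc(OC)c(Oc2cc(OC)c(OC)c(OC)c2Oc2cc(OC)c(Oc3cc(OC)c(OC)c(OC)c3)c(OC)c2)c(OC)c1
F2 | step 11 | hexamer formate, 4-(ArO)-3,5-dimethoxyphenyl formate | COc1cc(OC=O)cc(OC)c1Oc1cc(OC)c(OC)c(OC)c1Oc1cc(OC)c(Oc2cc(OC)c(OC)c(OC)c2Oc2cc(OC)c(Oc3cc(OC)c(OC)c(OC)c3)c(OC)c2)c(OC)c1
F3 | step 11 | hexamer phenol, 4-(ArO)-3,5-dimethoxyphenol | COc1cc(O)cc(OC)c1Oc1cc(OC)c(OC)c(OC)c1Oc1cc(OC)c(Oc2cc(OC)c(OC)c(OC)c2Oc2cc(OC)c(Oc3cc(OC)c(OC)c(OC)c3)c(OC)c2)c(OC)c1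
F0 | step 5 | none | none
F4 | step 12 | hexadeca-acetate of 23 | CC(=O)Oc1cc(OC(C)=O)c(Oc2cc(OC(C)=O)c(OC(C)=O)c(OC(C)=O)c2Oc2cc(OC(C)=O)c(Oc3cc(OC(C)=O)c(OC(C)=O)c(OC(C)=O)c3Oc3cc(OC(C)=O)c(Oc4cc(OC(C)=O)c(OC(C)=O)c(OC(C)=O)c4)c(OC(C)=O)c3)c(OC(C)=O)c2)c(OC(C)=O)c1
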